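Assumption: the SMILES is taken literally, i.e. a cis-fused decalin with 4a-H, 8a-CH3 and 4-OAc on the same face, (3R; 4S,4aR,8aS). Labdane labels (C5, C6, C10 …) are used in the explanations.

## Retrosynthetic overview

1. C6–OAc is added last, by α′-acetoxylation of cis-fused enone 17 on its convex face.
2. Ring A (C4–C5 bond, gem-dimethyl carbon, cis fusion) comes from a 6-exo MHAT radical conjugate addition of an isopropenyl tether onto the unsubstituted arm of cross-conjugated dienone 16.
3. 16 comes from bis-allylic oxidation of 1,4-diene 15, made by Negishi coupling of dienyl triflate 10 with the zinc reagent of chiral-pool iodide 13 (C13).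
4. 10 comes from ketone 8, made by B-alkyl Suzuki coupling on allyl ketone 6, which is set up by Pd-catalysed asymmetric allylation of the dienolate of 3 (sets C10).
5. Ring B is the arene itself: Birch dearomatisation of C2v-symmetric 2,6-dimethylanisole stops at unconjugated enone 3, whose surviving arene π-bond becomes C5=C6. Ring B is formed first, ring A last.

## Route

Step 1
Reactants: 1 2,6-dimethylanisole
Product: 3 (2RS,6RS)-2,6-dimethylcyclohex-3-en-1-one, via (6RS)-1-methoxy-2,6-dimethylcyclohexa-1,4-diene 2 (not isolated)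
Conditions: Li, NH3(l), t-BuOH, THF, −78 to −33 °C; then (CO2H)2, MeOH–H2O, 0 °C
Reagents that add atoms: water (O)
Why: Birch reduction of the anisole followed by kinetic hydrolysis of the enol ether stops at the unconjugated 3-enone, so aromaticity and the C2v symmetry are broken in one operation while one arene π-bond survives next to one of the two formerly equivalent C–CH3 carbons (future C5=C6 beside C10); both stereocentres formed here are unimportant, since one is overwritten in step 2 and the other erased in step 4.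

Step 2
Reactants: 3 (2RS,6RS)-2,6-dimethylcyclohex-3-en-1-one
Product: 6 (2S,6RS)-2,6-dimethyl-2-(prop-2-en-1-yl)cyclohex-3-en-1-one, via lithium (6RS)-2,6-dimethylcyclohexa-1,3-dien-1-olate 4 (not isolated), via trimethyl{[(6RS)-2,6-dimethylcyclohexa-1,3-dien-1-yl]oxy}stannane 5 (not isolated)
Conditions: LDA, DME, −78 °C; Me3SnCl; allyl acetate, [Pd(η3-C3H5)Cl]2 (2.5 mol %), DACH-phenyl Trost ligand (6 mol %, enantiomer giving (2S)-6), −78 °C to rt
Reagents that add atoms: allyl acetate (C=CCOC(C)=O)
Why: Trost-type Pd-catalysed asymmetric allylic alkylation: LDA removes the doubly activated (α-keto and allylic) proton, the extended tin dienolate is allylated at its α-carbon (deconjugative), and the chiral Pd–π-allyl pocket selects one enantiotopic face of the planar dienolate to set the quaternary centre 2S (= C10) with the remote 6-methyl as a spectator; the first run settles the choice of ligand enantiomer.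

Step 3
Reactants: 6 (2S,6RS)-2,6-dimethyl-2-(prop-2-en-1-yl)cyclohex-3-en-1-one
Product: 8 (2S,6RS)-2,6-dimethyl-2-(4-methylpent-4-en-1-yl)cyclohex-3-en-1-one, via (2S,6RS)-2-[3-(9-borabicyclo[3.3.1]nonan-9-yl)propyl]-2,6-dimethylcyclohex-3-en-1-one 7 (not isolated)
Conditions: 9-BBN, THF, 0 °C to rt; then 2-bromopropene, PdCl2(dppf) (3 mol %), 3 M aq NaOH, 60 °C
Reagents that add atoms: 2-bromopropene (CC(Br)=C)
Why: 9-BBN hydroborates only the terminal allyl double bond (anti-Markovnikov) and the B-alkyl Suzuki–Miyaura coupling installs the 1,1-disubstituted alkene needed for later radical generation; no stereocentre is affected.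

Step 4
Reactants: 8 (2S,6RS)-2,6-dimethyl-2-(4-methylpent-4-en-1-yl)cyclohex-3-en-1-one
Product: 10 (6S)-2,6-dimethyl-6-(4-methylpent-4-en-1-yl)cyclohexa-1,4-dien-1-yl trifluoromethanesulfonate, via potassium (6S)-2,6-dimethyl-6-(4-methylpent-4-en-1-yl)cyclohexa-1,4-dien-1-olate 9 (not isolated)
Conditions: KHMDS, THF, −78 °C; PhNTf2, −78 to 0 °C
Reagents that add atoms: N-phenylbis(trifluoromethanesulfonimide) (O=S(=O)(N(c1ccccc1)S(=O)(=O)C(F)(F)F)C(F)(F)F)
Why: Enol triflate formation: the ketone can enolise only towards the CH(CH3) carbon because the other α-carbon is quaternary, so one tetrasubstituted enolate forms and is O-sulfonylated, which also erases the spectator stereocentre.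

Step 5
Reactants: 11 (3R)-5-methoxy-3-methyl-5-oxopentanoic acid (methyl hydrogen (R)-3-methylglutarate)
Product: 12 methyl (3R)-5-hydroxy-3-methylpentanoate
Conditions: BH3·SMe2, THF, −15 to 0 °C; MeOH quench (used crude)
Reagents that add atoms: none
Why: Borane reduces the free carboxylic acid (via the acyloxyborane) much faster than the methyl ester, and the C3 stereocentre is untouched.

Step 6
Reactants: 12 methyl (3R)-5-hydroxy-3-methylpentanoate
Product: 13 methyl (3S)-5-iodo-3-methylpentanoate
Conditions: I2, PPh3, imidazole, CH2Cl2, 0 °C to rt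
Reagents that add atoms: iodine (II)
Why: Appel-type iodination by SN2 at the primary carbinol carbon; the stereocentre is untouched and only its CIP descriptor changes to S.

Step 7
Reactants: 10 (6S)-2,6-dimethyl-6-(4-methylpent-4-en-1-yl)cyclohexa-1,4-dien-1-yl trifluoromethanesulfonate; 13 methyl (3S)-5-iodo-3-methylpentanoate
Product: 15 methyl (3R)-5-[(6S)-2,6-dimethyl-6-(4-methylpent-4-en-1-yl)cyclohexa-1,4-dien-1-yl]-3-methylpentanoate, via [(3S)-5-methoxy-3-methyl-5-oxopentyl]zinc(II) iodide 14 (not isolated)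
Conditions: 13, Zn dust (activated), LiCl, THF, 40 °C; then 10, Pd(OAc)2 (3 mol %), SPhos (6 mol %), THF–NMP, 50 °C
Reagents that add atoms: none
Why: Zinc inserts into the primary C–I bond without touching the ester, and the alkylzinc undergoes Negishi cross-coupling with the alkenyl triflate, joining C11 to C9; no stereocentre is affected.

Step 8
Reactants: 15 methyl (3R)-5-[(6S)-2,6-dimethyl-6-(4-methylpent-4-en-1-yl)cyclohexa-1,4-dien-1-yl]-3-methylpentanoate
Product: 16 methyl (3R)-5-[(6S)-2,6-dimethyl-6-(4-methylpent-4-en-1-yl)-3-oxocyclohexa-1,4-dien-1-yl]-3-methylpentanoate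
Conditions: Rh2(cap)4 (1 mol %), t-BuOOH (70 % aq), K2CO3, CH2Cl2, rt
Reagents that add atoms: tert-butyl hydroperoxide (CC(C)(C)OO)
Why: Rh-catalysed allylic oxidation (tert-butylperoxyl H-abstraction) occurs at the only doubly allylic CH2 of the 1,4-diene and gives the cross-conjugated cyclohexa-2,5-dienone, as in the oxidation of Birch-type 1,4-dienes.

Step 9
Reactants: 16 methyl (3R)-5-[(6S)-2,6-dimethyl-6-(4-methylpent-4-en-1-yl)-3-oxocyclohexa-1,4-dien-1-yl]-3-methylpentanoate
Product: 17 methyl (3R)-3-methyl-5-[(4aR,8aS)-2,5,5,8a-tetramethyl-3-oxo-3,4,4a,5,6,7,8,8a-octahydronaphthalen-1-yl]pentanoate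
Conditions: Fe(acac)3 (30 mol %), PhSiH3, EtOH–(CH2OH)2, 60 °C
Reagents that add atoms: none
Why: Fe–H hydrogen-atom transfer (MHAT, Baran reductive olefin coupling) to the isopropenyl group gives the tertiary radical, which adds 6-exo-trig (Giese) to the unsubstituted enone β-carbon from the only face the tether can reach, so the new ring is necessarily cis-fused (4a-H on the face of the 8a-methyl, 4aR) and the gem-dimethyl carbon forms at the same time; the fully substituted enone arm is too hindered to compete.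

Step 10
Reactants: 17 methyl (3R)-3-methyl-5-[(4aR,8aS)-2,5,5,8a-tetramethyl-3-oxo-3,4,4a,5,6,7,8,8a-octahydronaphthalen-1-yl]pentanoate
Product: 18 methyl (3R)-5-[(4S,4aR,8aS)-4-acetoxy-2,5,5,8a-tetramethyl-3-oxo-3,4,4a,5,6,7,8,8a-octahydronaphthalen-1-yl]-3-methylpentanoate (CNP0192224.1)
Conditions: Mn(OAc)3·2H2O (3 equiv), benzene, reflux (Dean–Stark)
Reagents that add atoms: manganese(III) acetate (CC(=O)[O-].CC(=O)[O-].CC(=O)[O-].[Mn+3])
Why: Mn(OAc)3 α′-acetoxylation of the enone via its Mn(III) enolate/α-keto radical delivers acetate to the ring CH2 next to C=O from the convex face, anti to the adjacent gem-dimethyl-bearing ring, giving the 4S acetate, which should also be the more stable epimer if it equilibrates.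

## Compound list

1 | 2,6-dimethylanisole (2-methoxy-1,3-dimethylbenzene) | COc1c(C)cccc1C | starting material
2 | (6RS)-1-methoxy-2,6-dimethylcyclohexa-1,4-diene | COC1=C(C)CC=CC1C | intermediate (not isolated)
3 | (2RS,6RS)-2,6-dimethylcyclohex-3-en-1-one (cis/trans mixture) | CC1CC=CC(C)C1=O | intermediate
4 | lithium (6RS)-2,6-dimethylcyclohexa-1,3-dien-1-olate | [Li+].[O-]C1=C(C)C=CCC1C | intermediate (not isolated)
5 | trimethyl{[(6RS)-2,6-dimethylcyclohexa-1,3-dien-1-yl]oxy}stannane | C[Sn](C)(C)OC1=C(C)C=CCC1C | intermediate (not isolated)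
6 | (2S,6RS)-2,6-dimethyl-2-(prop-2-en-1-yl)cyclohex-3-en-1-one | CC1CC=C[C@](C)(CC=C)C1=O | intermediate
7 | (2S,6RS)-2-[3-(9-borabicyclo[3.3.1]nonan-9-yl)propyl]-2,6-dimethylcyclohex-3-en-1-one | CC1CC=C[C@](C)(CCCB2C3CCCC2CCC3)C1=O | intermediate (not isolated)
8 | (2S,6RS)-2,6-dimethyl-2-(4-methylpent-4-en-1-yl)cyclohex-3-en-1-one | CC1CC=C[C@](C)(CCCC(C)=C)C1=O | intermediate
9 | potassium (6S)-2,6-dimethyl-6-(4-methylpent-4-en-1-yl)cyclohexa-1,4-dien-1-olate | [K+].CC1=C([O-])[C@@](C)(CCCC(C)=C)C=CC1 | intermediate (not isolated)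
10 | (6S)-2,6-dimethyl-6-(4-methylpent-4-en-1-yl)cyclohexa-1,4-dien-1-yl trifluoromethanesulfonate | CC1=C(OS(=O)(=O)C(F)(F)F)[C@@](C)(CCCC(C)=C)C=CC1 | intermediate
11 | (3R)-5-methoxy-3-methyl-5-oxopentanoic acid (methyl hydrogen (R)-3-methylglutarate) | COC(=O)C[C@H](C)CC(=O)O | starting material
12 | methyl (3R)-5-hydroxy-3-methylpentanoate | COC(=O)C[C@H](C)CCO | intermediate
13 | methyl (3S)-5-iodo-3-methylpentanoate | COC(=O)C[C@H](C)CCI | intermediate
14 | [(3S)-5-methoxy-3-methyl-5-oxopentyl]zinc(II) iodide | COC(=O)C[C@H](C)CC[Zn]I | intermediate (not isolated)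
15 | methyl (3R)-5-[(6S)-2,6-dimethyl-6-(4-methylpent-4-en-1-yl)cyclohexa-1,4-dien-1-yl]-3-methylpentanoate | COC(=O)C[C@H](C)CCC1=C(C)CC=C[C@]1(C)CCCC(C)=C | intermediate
16 | methyl (3R)-5-[(6S)-2,6-dimethyl-6-(4-methylpent-4-en-1-yl)-3-oxocyclohexa-1,4-dien-1-yl]-3-methylpentanoate | COC(=O)C[C@H](C)CCC1=C(C)C(=O)C=C[C@]1(C)CCCC(C)=C | intermediate
17 | methyl (3R)-3-methyl-5-[(4aR,8aS)-2,5,5,8a-tetramethyl-3-oxo-3,4,4a,5,6,7,8,8a-octahydronaphthalen-1-yl]pentanoate | COC(=O)C[C@H](C)CCC1=C(C)C(=O)C[C@@H]2C(C)(C)CCC[C@]12C | intermediate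
18 | methyl (3R)-5-[(4S,4aR,8aS)-4-acetoxy-2,5,5,8a-tetramethyl-3-oxo-3,4,4a,5,6,7,8,8a-octahydronaphthalen-1-yl]-3-methylpentanoate | COC(=O)C[C@H](C)CCC1=C(C)C(=O)[C@@H](OC(C)=O)[C@@H]2C(C)(C)CCC[C@]12C | target

## Step count and risks

Total steps: 10. Longest linear sequence: 8 (steps 1, 2, 3, 4, 7, 8, 9, 10); the side chain adds steps 5 and 6.

The three steps most likely to fail:

**Step 2 (asymmetric allylation of the dienolate).** The risks are α′- or γ-allylation, O-allylation and modest ee on this extended, hindered enolate. The fallback sets out from 3 and generates the enolate regiospecifically inside the catalyst instead of intermolecularly. O-acylation of the lithium dienolate (LiHMDS, TMEDA, allyl chloroformate, THF, −78 °C) gives prop-2-en-1-yl (6RS)-2,6-dimethylcyclohexa-1,3-dien-1-yl carbonate F1, which is isolated. Stoltz-type decarboxylative asymmetric allylation of F1 (Pd2(dba)3, (R)-t-BuPHOX, THF, 25 °C) loses CO2 and couples within the ion pair at the α-carbon. The R ligand is chosen by analogy with (S)-t-BuPHOX giving (S)-2-allyl-2-methylcyclohexanone; the descriptor is inverted here because C3 is sp2. The route is rejoined at 6, one step longer.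

**Step 9 (MHAT radical cyclisation).** The risks are plain reduction of the isopropenyl group or Fe–H attack on the dienone. The fallback sets out from 16 and makes the same tertiary radical from a halide. Markovnikov addition of dry HBr (CH2Cl2, −40 °C, dark) to the 1,1-disubstituted alkene gives methyl (3R)-5-[(6S)-6-(4-bromo-4-methylpentyl)-2,6-dimethyl-3-oxocyclohexa-1,4-dien-1-yl]-3-methylpentanoate F2. Tin-hydride Giese cyclisation of F2 (Bu3SnH added slowly, AIBN, benzene, 80 °C) closes the same cis-fused ring and rejoins the route at 17, one step longer.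

**Step 10 (α′-acetoxylation).** The risks are low conversion, γ-oxidation, or the wrong C4 epimer. The fallback sets out from 17 and installs the oxygen by enolate oxidation. Kinetic α′-enolisation and silylation (LiHMDS, TMSCl, THF, −78 °C) gives methyl (3R)-3-methyl-5-[(4aR,8aS)-2,5,5,8a-tetramethyl-3-[(trimethylsilyl)oxy]-4a,5,6,7,8,8a-hexahydronaphthalen-1-yl]pentanoate F3. Rubottom oxidation of F3 from the convex face (DMDO, acetone, −40 °C; then citric acid, MeOH) gives methyl (3R)-5-[(4S,4aR,8aS)-4-hydroxy-2,5,5,8a-tetramethyl-3-oxo-3,4,4a,5,6,7,8,8a-octahydronaphthalen-1-yl]-3-methylpentanoate F4. Acetylation of F4 (Ac2O, DMAP, pyridine) rejoins the route at 18, two steps longer.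

## Further compounds

F1 | step 2 | prop-2-en-1-yl (6RS)-2,6-dimethylcyclohexa-1,3-dien-1-yl carbonate | C=CCOC(=O)OC1=C(C)C=CCC1C
F2 | step 9 | methyl (3R)-5-[(6S)-6-(4-bromo-4-methylpentyl)-2,6-dimethyl-3-oxocyclohexa-1,4-dien-1-yl]-3-methylpentanoate | COC(=O)C[C@H](C)CCC1=C(C)C(=O)C=C[C@]1(C)CCCC(C)(C)Br
F3 | step 10 | methyl (3R)-3-methyl-5-[(4aR,8aS)-2,5,5,8a-tetramethyl-3-[(trimethylsilyl)oxy]-4a,5,6,7,8,8a-hexahydronaphthalen-1-yl]pentanoate | COC(=O)C[C@H](C)CCC1=C(C)C(O[Si](C)(C)C)=C[C@@H]2C(C)(C)CCC[C@]12C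
F4 | step 10 | methyl (3R)-5-[(4S,4aR,8aS)-4-hydroxy-2,5,5,8a-tetramethyl-3-oxo-3,4,4a,5,6,7,8,8a-octahydronaphthalen-1-yl]-3-methylpentanoate | COC(=O)C[C@H](C)CCC1=C(C)C(=O)[C@@H](O)[C@@H]2C(C)(C)CCC[C@]12C
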